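**Plan**

- Retrosynthesis: both esters are cut first (C4–O aroyl, C1–O acetyl), then the C4 carbinol goes back to a ketone and the C7 ketone to a methylene. Ring A is then cut at C1–C2 and at C3–C3a into a methyl isopropyl ketone and a seven-membered 1,4-keto aldehyde, which goes back to an achiral cross-conjugated cycloheptadienone and a furan/oxyallyl (4+3) adduct.
- Enabling feature: in ring A the pairs C1–O/C3 and C3–O/C4=O are two β-oxygenated carbonyl (aldol) relationships that share the isopropyl-bearing carbon C3. The cyclopentane C1–C2–C3–C3a–C8a is therefore the double aldol adduct of a methyl ketone (C2–C3) across a 1,4-keto aldehyde (C1, C8a, C3a, C4).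
- Forward: ring B first ((4+3) cycloaddition, hydrogenation, double β-elimination, asymmetric conjugate addition, ozonolysis), then ring A in one flask by an aldol–aldol annulation, then C7 oxidation, C4 reduction and the two acylations.
- Stereochemistry: C8a from ligand-controlled conjugate addition; C1 from D-proline; C3 and C3a from the lithium-chelated, reversible ring closure (trans fusion); C4 from hydroxyl-directed, anti-selective hydride delivery.

Key step: step 6

Assumption: azulene numbering is used for the bicyclic compounds (C1 acetoxy carbon, C3 isopropyl carbinol carbon, C3a/C8a ring fusion, C4 aroyloxy carbon, C7 ketone carbon), and the drawn configuration is read as absolute (1S,3S,3aR,4R,8aS).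

**Step 1**
Reactants: 1 2,5-dimethylfuran; 2 1,1,3,3-tetrabromopropan-2-one
Product: 4 meso-(1R,5S)-1,5-dimethyl-8-oxabicyclo[3.2.1]oct-6-en-3-one, via dibromo cycloadduct 3 (not isolated)
Conditions: Zn, B(OEt)3, THF, 0 °C → rt; then Zn–Cu couple, NH4Cl, MeOH, rt
Reagents that add atoms: none
Why: Zinc reduces the tetrabromo ketone to a dibromo-oxyallyl cation that undergoes the (4+3) oxyallyl cycloaddition with the electron-rich furan, and reductive removal of both bromines then gives the meso bridged ketone, whose bridgehead centres are fixed by the ring system.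

**Step 2**
Reactants: 4 meso-(1R,5S)-1,5-dimethyl-8-oxabicyclo[3.2.1]oct-6-en-3-one
Product: 5 meso-(1R,5S)-1,5-dimethyl-8-oxabicyclo[3.2.1]octan-3-one
Conditions: H2 (1 atm), 10% Pd/C, EtOAc, rt
Reagents that add atoms: none
Why: Catalytic hydrogenation saturates the strained bridging alkene and touches neither the ketone nor the ether, and no new stereocentre arises.

**Step 3**
Reactants: 5 meso-(1R,5S)-1,5-dimethyl-8-oxabicyclo[3.2.1]octan-3-one
Product: 7 3,6-dimethylcyclohepta-2,6-dien-1-one, via hydroxy enone 6 (not isolated)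
Conditions: p-TsOH·H2O (10 mol %), benzene, reflux, Dean–Stark; stopped at full conversion
Reagents that add atoms: none
Why: Acid opens the tertiary bridging ether β to the ketone (E1-type retro-oxa-Michael elimination) and then dehydrates the tertiary β-hydroxy ketone (aldol-type dehydration), and removal of water drives the sequence to the achiral, mirror-symmetric cross-conjugated dienone.

**Step 4**
Reactants: 7 3,6-dimethylcyclohepta-2,6-dien-1-one; 8 hex-1-yne
Product: 10 (6S)-6-[(1E)-hex-1-en-1-yl]-3,6-dimethylcyclohept-2-en-1-one, via alkenylalane 9 (not isolated)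
Conditions: 8, iBu2AlH, hexane, 55 °C; then 7, CuTC (CuO2CC4H3S, 10 mol %), chiral phosphinamine ligand of the SimplePhos type (11 mol %, enantiomer chosen for the S product), Et2O/THF, −30 °C; aq. HCl work-up
Reagents that add atoms: none
Why: syn-Hydroalumination gives the (E)-alkenylalane, and its copper-catalysed asymmetric conjugate addition to one of the two equivalent β-methyl enone units of the achiral dienone creates the all-carbon quaternary centre C8a (S) under ligand control, the resulting aluminium dienolate preventing a second addition.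

**Step 5**
Reactants: 10 (6S)-6-[(1E)-hex-1-en-1-yl]-3,6-dimethylcyclohept-2-en-1-one
Product: 11 (1S)-1,5-dimethyl-3-oxocyclohept-4-ene-1-carbaldehyde
Conditions: O3, CH2Cl2/MeOH, Sudan Red 7B (indicator), −78 °C; then Me2S, −78 °C → rt
Reagents that add atoms: ozone, [O-][O+]=O
Why: Ozonolysis with a dye end-point cleaves the electron-rich 1,2-disubstituted alkene far faster than the electron-poor trisubstituted enone alkene, so reductive work-up unveils the non-enolisable neopentyl aldehyde without touching C8a.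

**Step 6**
Reactants: 11 (1S)-1,5-dimethyl-3-oxocyclohept-4-ene-1-carbaldehyde; 12 3-methylbutan-2-one
Product: 14 (1S,3S,3aS,8aS)-1,3-dihydroxy-6,8a-dimethyl-3-(propan-2-yl)-2,3,3a,7,8,8a-hexahydroazulen-4(1H)-one, via aldol adduct 13 (not isolated)
Conditions: D-proline (30 mol %), 12 as solvent, rt; volatiles removed in vacuo; then LDA (LiN(i-Pr)2, 3.0 equiv), THF, −78 → −20 °C; AcOH, −78 °C
Reagents that add atoms: none
Why: The enamine formed from D-proline and the methyl group of 12 adds to the aldehyde of 11 (C1–C2), and after removal of the excess ketone two equivalents of amide base turn aldol 13 into its alkoxide/cross-conjugated dienolate dianion, whose α′ carbon C3a adds to the isopropyl ketone (C3–C3a), so ring A is built by a one-flask aldol–aldol (3+2) annulation. The closest known reaction types are the proline-catalysed aldol addition of methyl ketones to α-quaternary aldehydes and the base-mediated intramolecular aldol addition of 1,6-diketones to 2-acylcyclopentanols. Ring A closes in the 5-(enolexo)-exo-trig mode. C1 (S) is fixed by the catalyst through the usual enamine–carboxylic acid transition state, C3 by the lithium chelate that holds the C1 alkoxide, the C3 carbonyl oxygen and the enolate oxygen on one face in a closed chair-like transition state (C1–O, C3–O and C4 all cis), and C3a follows from the same chelate, which for the 1S alkoxide puts C4 cis to the angular methyl group, that is the trans ring fusion. The step needs attack at the aldehyde and not at the enone (the aldehyde is the stronger, non-enolisable electrophile), α′-selective enolisation (the adjacent alkoxide deactivates C2–H and the isopropyl methine is hindered) and the trans-fused aldol (the tertiary aldolate forms reversibly at −20 °C, so isomers that cannot keep all three oxygens on lithium should revert and the fully chelated one should accumulate).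

**Step 7**
Reactants: 14 (1S,3S,3aS,8aS)-1,3-dihydroxy-6,8a-dimethyl-3-(propan-2-yl)-2,3,3a,7,8,8a-hexahydroazulen-4(1H)-one
Product: 15 (1S,3S,3aS,8aS)-3-hydroxy-6,8a-dimethyl-4-oxo-3-(propan-2-yl)-1,2,3,3a,4,7,8,8a-octahydroazulen-1-yl acetate
Conditions: Ac2O, pyridine, DMAP (cat.), CH2Cl2, 0 °C → rt
Reagents that add atoms: acetic anhydride, CC(=O)OC(C)=O
Why: Nucleophile-catalysed acylation esterifies the secondary C1 hydroxyl, while the tertiary C3 hydroxyl flanked by the isopropyl group stays free.

**Step 8**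
Reactants: 15 (1S,3S,3aS,8aS)-3-hydroxy-6,8a-dimethyl-4-oxo-3-(propan-2-yl)-1,2,3,3a,4,7,8,8a-octahydroazulen-1-yl acetate
Product: 16 (1S,3S,3aS,8aS)-3-hydroxy-6,8a-dimethyl-4,7-dioxo-3-(propan-2-yl)-1,2,3,3a,4,7,8,8a-octahydroazulen-1-yl acetate
Conditions: Rh2(cap)4 (cap = caprolactamate, 1 mol %), t-BuOOH (70% aq., 5 equiv), ClCH2CH2Cl, 40 °C
Reagents that add atoms: tert-butyl hydroperoxide, CC(C)(C)OO
Why: Dirhodium-catalysed radical allylic (γ) oxidation with tert-butyl hydroperoxide converts the ring methylene C7, the only secondary position γ to the enone carbonyl, into a ketone, the enone-to-ene-dione conversion that is routine for cyclic β,β-disubstituted enones.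

**Step 9**
Reactants: 16 (1S,3S,3aS,8aS)-3-hydroxy-6,8a-dimethyl-4,7-dioxo-3-(propan-2-yl)-1,2,3,3a,4,7,8,8a-octahydroazulen-1-yl acetate
Product: 17 (1S,3S,3aR,4R,8aS)-3,4-dihydroxy-6,8a-dimethyl-7-oxo-3-(propan-2-yl)-1,2,3,3a,4,7,8,8a-octahydroazulen-1-yl acetate
Conditions: Me4NBH(OAc)3 (5 equiv), MeCN/AcOH (1:1), −30 → −20 °C
Reagents that add atoms: none
Why: In the Evans–Saksena reduction the C3 hydroxyl exchanges onto boron and the alkoxyborohydride delivers hydride intramolecularly to the β-face of the neighbouring C4 carbonyl, which sets C4 (R, anti-1,3-diol) and leaves the distant C7 carbonyl, which this mild reagent should not reduce without direction, intact.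

**Step 10**
Reactants: 17 (1S,3S,3aR,4R,8aS)-3,4-dihydroxy-6,8a-dimethyl-7-oxo-3-(propan-2-yl)-1,2,3,3a,4,7,8,8a-octahydroazulen-1-yl acetate; 18 4-[(tert-butyldimethylsilyl)oxy]benzoic acid
Product: 19 (1S,3S,3aR,4R,8aS)-1-acetoxy-3-hydroxy-6,8a-dimethyl-7-oxo-3-(propan-2-yl)-1,2,3,3a,4,7,8,8a-octahydroazulen-4-yl 4-[(tert-butyldimethylsilyl)oxy]benzoate
Conditions: DCC, DMAP (cat.), CH2Cl2, rt
Reagents that add atoms: none
Why: Steglich esterification acylates the only secondary hydroxyl (allylic C4–OH), the tertiary C3–OH being too hindered, and the silyl ether keeps the phenol from self-condensation.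

**Step 11**
Reactants: 19 (1S,3S,3aR,4R,8aS)-1-acetoxy-3-hydroxy-6,8a-dimethyl-7-oxo-3-(propan-2-yl)-1,2,3,3a,4,7,8,8a-octahydroazulen-4-yl 4-[(tert-butyldimethylsilyl)oxy]benzoate
Product: 20 (1S,3S,3aR,4R,8aS)-1-acetoxy-3-hydroxy-6,8a-dimethyl-7-oxo-3-(propan-2-yl)-1,2,3,3a,4,7,8,8a-octahydroazulen-4-yl 4-hydroxybenzoate
Conditions: KHF2, MeOH, rt
Reagents that add atoms: none
Why: Bifluoride in methanol cleaves aryl silyl ethers selectively (fluoride-mediated desilylation), so the phenol is released while both esters, the enone and the tertiary alcohol should survive.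

**Compound list**

1 | 2,5-dimethylfuran | Cc1ccc(C)o1 | starting material
2 | 1,1,3,3-tetrabromopropan-2-one | O=C(C(Br)Br)C(Br)Br | starting material
3 | 2,4-dibromo-1,5-dimethyl-8-oxabicyclo[3.2.1]oct-6-en-3-one (bromide epimers) | C[C@@]12C(Br)C(=O)C(Br)[C@@](C)(O1)C=C2 | intermediate
4 | meso-(1R,5S)-1,5-dimethyl-8-oxabicyclo[3.2.1]oct-6-en-3-one | C[C@@]12CC(=O)C[C@@](C)(O1)C=C2 | intermediate
5 | meso-(1R,5S)-1,5-dimethyl-8-oxabicyclo[3.2.1]octan-3-one | C[C@@]12CC(=O)C[C@@](C)(O1)CC2 | intermediate
6 | rac-6-hydroxy-3,6-dimethylcyclohept-2-en-1-one | CC1=CC(=O)CC(C)(O)CC1 | intermediate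
7 | 3,6-dimethylcyclohepta-2,6-dien-1-one | CC1=CC(=O)C=C(C)CC1 | intermediate
8 | hex-1-yne | CCCCC#C | starting material
9 | [(1E)-hex-1-en-1-yl]bis(2-methylpropyl)aluminium | CCCC/C=C/[Al](CC(C)C)CC(C)C | intermediate
10 | (6S)-6-[(1E)-hex-1-en-1-yl]-3,6-dimethylcyclohept-2-en-1-one | CCCC/C=C/[C@]1(C)CC(=O)C=C(C)CC1 | intermediate
11 | (1S)-1,5-dimethyl-3-oxocyclohept-4-ene-1-carbaldehyde | O=C[C@]1(C)CC(=O)C=C(C)CC1 | intermediate
12 | 3-methylbutan-2-one | CC(=O)C(C)C | starting material
13 | (6S)-6-[(1S)-1-hydroxy-4-methyl-3-oxopentyl]-3,6-dimethylcyclohept-2-en-1-one | O[C@@H](CC(=O)C(C)C)[C@]1(C)CC(=O)C=C(C)CC1 | intermediate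
14 | (1S,3S,3aS,8aS)-1,3-dihydroxy-6,8a-dimethyl-3-(propan-2-yl)-2,3,3a,7,8,8a-hexahydroazulen-4(1H)-one | O[C@H]1C[C@](O)(C(C)C)[C@H]2C(=O)C=C(C)CC[C@]12C | intermediate
15 | (1S,3S,3aS,8aS)-3-hydroxy-6,8a-dimethyl-4-oxo-3-(propan-2-yl)-1,2,3,3a,4,7,8,8a-octahydroazulen-1-yl acetate | CC(=O)O[C@H]1C[C@](O)(C(C)C)[C@H]2C(=O)C=C(C)CC[C@]12C | intermediate
16 | (1S,3S,3aS,8aS)-3-hydroxy-6,8a-dimethyl-4,7-dioxo-3-(propan-2-yl)-1,2,3,3a,4,7,8,8a-octahydroazulen-1-yl acetate | CC(=O)O[C@H]1C[C@](O)(C(C)C)[C@H]2C(=O)C=C(C)C(=O)C[C@]12C | intermediate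
17 | (1S,3S,3aR,4R,8aS)-3,4-dihydroxy-6,8a-dimethyl-7-oxo-3-(propan-2-yl)-1,2,3,3a,4,7,8,8a-octahydroazulen-1-yl acetate | CC(=O)O[C@H]1C[C@](O)(C(C)C)[C@H]2[C@H](O)C=C(C)C(=O)C[C@]12C | intermediate
18 | 4-[(tert-butyldimethylsilyl)oxy]benzoic acid | CC(C)(C)[Si](C)(C)Oc1ccc(cc1)C(=O)O | starting material
19 | (1S,3S,3aR,4R,8aS)-1-acetoxy-3-hydroxy-6,8a-dimethyl-7-oxo-3-(propan-2-yl)-1,2,3,3a,4,7,8,8a-octahydroazulen-4-yl 4-[(tert-butyldimethylsilyl)oxy]benzoate | CC(=O)O[C@H]1C[C@](O)(C(C)C)[C@H]2[C@H](OC(=O)c3ccc(O[Si](C)(C)C(C)(C)C)cc3)C=C(C)C(=O)C[C@]12C | intermediate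
20 | (1S,3S,3aR,4R,8aS)-1-acetoxy-3-hydroxy-6,8a-dimethyl-7-oxo-3-(propan-2-yl)-1,2,3,3a,4,7,8,8a-octahydroazulen-4-yl 4-hydroxybenzoate | CC(=O)O[C@H]1C[C@](O)(C(C)C)[C@H]2[C@H](OC(=O)c3ccc(O)cc3)C=C(C)C(=O)C[C@]12C | target

Total step count: 11. Longest linear sequence: 11 steps (1 → 20).

**Steps most likely to fail**

1. Step 6. The enamine aldol may be slow on this hindered aldehyde/ketone pair, and the C1 configuration may erode by retro-aldol at the dianion stage. The ring may also close through a non-chelated transition state to the cis-fused aldol; neither the kinetic nor the thermodynamic preference for the trans fusion is secured by precedent. Fallback, from 11 back to 14: the two bonds would be made in separate operations under Lewis-acid instead of enamine control. Ketone 12 is converted (LDA, Me3SiCl, THF, −78 °C) into 3-methyl-2-(trimethylsilyloxy)but-1-ene F1. A Mukaiyama aldol addition of F1 to 11 under a chiral tryptophan-derived B-butyl oxazaborolidinone Lewis acid (20 mol %, EtCN, −78 °C, enantiomer chosen for the 1S carbinol) should give (6S)-3,6-dimethyl-6-[(1S)-4-methyl-3-oxo-1-(trimethylsilyloxy)pentyl]cyclohept-2-en-1-one F2. Acidic work-up (1 M HCl, THF) desilylates F2 to 13, which is now isolated and purified. 13 is then cyclised in its own step with BrMgN(i-Pr)2 (2.5 equiv, THF, −40 → 0 °C), whose magnesium chelate should hold the three oxygens more firmly than lithium, to return to the route at 14.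

2. Step 4. The cross-conjugated dienone may give low enantioselectivity, competing 1,2-addition or double-bond migration under the Lewis-acidic alane. Fallback, from 7 back to 11: iminium catalysis in place of organometallic addition. Nitromethane (excess) with 9-amino-9-deoxy-epi-quinine or its pseudo-enantiomer (20 mol %, chosen for the S product) and benzoic acid at 40 °C, run to mono-addition, should give (6S)-3,6-dimethyl-6-(nitromethyl)cyclohept-2-en-1-one F3. A reductive Nef reaction (aq. TiCl3, NH4OAc, DME, rt) then converts F3 into aldehyde 11.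

3. Step 8. Oxidation may also occur at the C6 methyl group or go further, the β-hydroxy ene-dione may dehydrate or undergo retro-aldol cleavage, and in step 9 the ene-dione may suffer undirected conjugate reduction. Fallback, from 15 back to 19: the order of reduction and oxidation is inverted so that no ene-dione is handled.
   - Evans–Saksena reduction of enone 15 (Me4NBH(OAc)3, MeCN/AcOH, −30 °C) should give (1S,3S,3aR,4R,8aS)-3,4-dihydroxy-6,8a-dimethyl-3-(propan-2-yl)-1,2,3,3a,4,7,8,8a-octahydroazulen-1-yl acetate F4.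
   - Steglich esterification of F4 with 18 (DCC, DMAP, CH2Cl2) gives (1S,3S,3aR,4R,8aS)-1-acetoxy-3-hydroxy-6,8a-dimethyl-3-(propan-2-yl)-1,2,3,3a,4,7,8,8a-octahydroazulen-4-yl 4-[(tert-butyldimethylsilyl)oxy]benzoate F5.
   - Allylic hydroxylation of F5 with SeO2 (cat.) and t-BuOOH (CH2Cl2, rt) should take place at the ring methylene on the more substituted alkene carbon, by the usual site rule of the ene oxidation. It gives (1S,3S,3aR,4R,8aS)-1-acetoxy-3,7-dihydroxy-6,8a-dimethyl-3-(propan-2-yl)-1,2,3,3a,4,7,8,8a-octahydroazulen-4-yl 4-[(tert-butyldimethylsilyl)oxy]benzoate F6 (C7 epimers).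
   - Dess–Martin periodinane (CH2Cl2, rt) oxidises F6 to 19.

**Further compounds**

F1 | step 6 | 3-methyl-2-(trimethylsilyloxy)but-1-ene | CC(C)C(=C)O[Si](C)(C)C
F2 | step 6 | (6S)-3,6-dimethyl-6-[(1S)-4-methyl-3-oxo-1-(trimethylsilyloxy)pentyl]cyclohept-2-en-1-one | C[Si](C)(C)O[C@@H](CC(=O)C(C)C)[C@]1(C)CC(=O)C=C(C)CC1
F3 | step 4 | (6S)-3,6-dimethyl-6-(nitromethyl)cyclohept-2-en-1-one | [O-][N+](=O)C[C@]1(C)CC(=O)C=C(C)CC1
F4 | step 8 | (1S,3S,3aR,4R,8aS)-3,4-dihydroxy-6,8a-dimethyl-3-(propan-2-yl)-1,2,3,3a,4,7,8,8a-octahydroazulen-1-yl acetate | CC(=O)O[C@H]1C[C@](O)(C(C)C)[C@H]2[C@H](O)C=C(C)CC[C@]12C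
F5 | step 8 | (1S,3S,3aR,4R,8aS)-1-acetoxy-3-hydroxy-6,8a-dimethyl-3-(propan-2-yl)-1,2,3,3a,4,7,8,8a-octahydroazulen-4-yl 4-[(tert-butyldimethylsilyl)oxy]benzoate | CC(=O)O[C@H]1C[C@](O)(C(C)C)[C@H]2[C@H](OC(=O)c3ccc(O[Si](C)(C)C(C)(C)C)cc3)C=C(C)CC[C@]12C
F6 | step 8 | (1S,3S,3aR,4R,8aS)-1-acetoxy-3,7-dihydroxy-6,8a-dimethyl-3-(propan-2-yl)-1,2,3,3a,4,7,8,8a-octahydroazulen-4-yl 4-[(tert-butyldimethylsilyl)oxy]benzoate (C7 epimers) | CC(=O)O[C@H]1C[C@](O)(C(C)C)[C@H]2[C@H](OC(=O)c3ccc(O[Si](C)(C)C(C)(C)C)cc3)C=C(C)C(O)C[C@]12C
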